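Slowness first: in ochre the product stands at 3% after 1.50 min, yet the starting material has dropped to 58%.

| setting | ochre | red | dusk | dawn | summer | noon |
|---|---|---|---|---|---|---|
| starting material | 0.050 M | 0.10 M | 0.050 M (fed, over 2.0 min) | 0.050 M | 0.050 M | 0.050 M |
| partner | 0.025 M | 0.025 M | 0.0250 M | 0.0250 M (in portions, 5, over 2.0 min) | 0.0250 M | 0.0250 M (fed, over 2.0 min) |
| remark | run made earlier | run made earlier | all else is in the flask from the start; the feed brings no volume worth counting | first portion at the start, last at 2.0 min | everything together at the start | all else is in the flask from the start; the feed brings no volume worth counting |
| time |  |  | 5.0 min | 5.0 min | 5.0 min | 5.0 min |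

- ochre (time / min: product / %, starting material / %): 0.833: 2, 69; 1.50: 3, 58; 2.50: 15, 33; 3.00: 20, 21
- red (time / s: product / %, starting material / %): 10.0: 0, 86; 20.0: 0, 75; 40.0: 0, 57; 60.0: 3, 45

(scatter of a reading: 2 percentage points)

- which flask leads in amount of product, in percent of the starting material charged ("all alike" within 1.5 percentage points) (dusk / dawn / summer / noon / all alike)
- how much product is there at the end, in percent of the starting material charged: dusk
- how much product is there at the end, in percent of the starting material charged: dawn
- how much product is there at the end, in percent of the starting material charged: summer
- how much product is there at the end, in percent of the starting material charged: noon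

Where did the charge go? Not into product: red shows 0% of it at 40.0 s, with 57% left. So work with f, the fraction of the charge left.

Why plot the inverse of f? A second-order loss makes that inverse climb on a straight line from one, at a pace proportional to the charge. Red's reading at 40.0 s gives the pace, with that reading's scatter; scaled to the ochre charge it is the climb, the rise per minute of the inverse of f at 0.050 M, 0.566 min⁻¹.

Does another run agree? Ochre's first reading is 69%, and the line gives 68.0%, inside the scatter of 2 percentage points.

Now the weak spot: does the line hold late? No. At 2.50 min it gives 41.4%, and ochre reads lower, at 33%, with product at 15%. The ochre readings point to a second exit, late in the run.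

And at 5.0 min? For summer the line gives 26.1% as the part of the charge outside the second-order loss. Both runs hold the same partner level, so its part is untested. If the late exit goes with the partner level, dosing holds that level down, and noon and dawn may stay on the line, at 46.9% by 2.0 min. Dusk's charge enters on average 1.00 min late, so its average age at the end is 4.00 min, and the line at that age gives 30.6%, a rough mark. My own reckoning therefore puts dusk level with summer or ahead, and, if that condition on the partner holds, noon and dawn behind.

The forecast differs: summer leads at 41%, with dawn 36%, noon 35% and dusk 28%. Its grounds: “Feeding the starting material keeps its concentration low, delaying the intermediate by nearly a minute, so dusk falls lowest.”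

The flasks give dusk 38.9%, the highest, then summer 36.8%, dawn 15.1% and noon 14.2%.

    starting material + partner + by-product → product + 2 by-product (k = 5100 L² mol⁻² min⁻¹)
    2 starting material → homo dimer (k = 5.50 L mol⁻¹ min⁻¹)
    starting material + partner → product + by-product (k = 0.00260 L mol⁻¹ min⁻¹)

The second-order loss is the homo dimer. In noon the line's 46.9% stands against 47.6% left at 2.00 min, and its 26.1% against 29.4% outside the homo dimer at 5.00 min. The neighbour is dusk with 0.020 M of starting material. Its climb scales with the charge to 0.226 min⁻¹, so at age 4.00 min the line leaves 52.5%. That flask holds 56.2% outside the homo dimer at 5.00 min, with product at 4.87%.

All runs were generated by integration with made-up constants; the scatter is artificial.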